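**Plan**

- Retrosynthesis: the C8(ring A)–CH2–C6(ring B) bridge is cut first, then ring B at C1–C6 (Dieckmann) and C2–C3 (C-acylation of methyl acetoacetate), then the C4–C5 bond of the resulting 2-acetyl β-keto aldehyde (1,2-acyl shift), then the epoxide and the E-allylic alcohol back to geranyl bromide; the pyran of ring A is cut at C4–C4a back to an aryl propargyl ether.
- Enabling feature: C4 of ring B (the cyclohexadienone) is a quaternary carbon between the two carbonyl-level carbons C3 and C5, i.e. the central carbon of a 2,2-disubstituted 1,3-dicarbonyl. This is the retron of an acyl shift in an α,β-epoxy ketone whose tertiary epoxide carbon already carries the methyl and geranyl groups.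
- Forward: the chain is built linearly (steps 1–9), ring B is closed in step 11, the pyran of ring A in step 13, and the halves are joined through the methylene bridge in step 15.
- Stereochemistry: the only stereocentre (C4 of ring B) comes from the Sharpless epoxidation (step 4) and is transferred with inversion to the quaternary carbon in the acyl shift; the E olefins come from geranyl bromide and syn-carboalumination.

Key step: step 8

Remark: ring B is drawn throughout as the 3,5-dihydroxycyclohexa-2,5-dien-1-one tautomer of the target SMILES, and the descriptor 4R refers to that tautomer.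

**Route**

Step 1
Reactants: 1 geranyl bromide [(2E)-1-bromo-3,7-dimethylocta-2,6-diene]; 2 ethynyltrimethylsilane
Product: 4 trimethyl[(4E)-5,9-dimethyldeca-4,8-dien-1-yn-1-yl]silane, via [(trimethylsilyl)ethynyl]magnesium bromide 3 (not isolated)
Conditions: EtMgBr, THF, 0 °C to rt; then CuBr·SMe2 (5 mol %), 1, THF, 50 °C
Reagents that add atoms: none
Why: Copper-catalysed SN2 coupling of an alkynyl Grignard reagent with a primary allylic bromide is a standard route to skipped enynes and should leave the E olefin of the geranyl unit unchanged.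

Step 2
Reactants: 4 trimethyl[(4E)-5,9-dimethyldeca-4,8-dien-1-yn-1-yl]silane
Product: 5 (4E)-5,9-dimethyldeca-4,8-dien-1-yne
Conditions: K2CO3 (cat.), MeOH, rt
Reagents that add atoms: none
Why: Base-catalysed methanolysis of the C(sp)–Si bond (protodesilylation) is routine and mild enough not to isomerise the 1,4-enyne.

Step 3
Reactants: 5 (4E)-5,9-dimethyldeca-4,8-dien-1-yne
Product: 8 (2E,5E)-3,6,10-trimethylundeca-2,5,9-trien-1-ol, via alkenyldimethylalane 6 (not isolated), via lithium alkenylaluminate 7 (not isolated)
Conditions: AlMe3 (2 equiv), Cp2ZrCl2 (25 mol %), CH2Cl2, 0 °C to rt; then n-BuLi, THF/hexane, −78 °C; (CH2O)n, rt; aq. HCl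
Reagents that add atoms: trimethylaluminium, C[Al](C)C; paraformaldehyde (formaldehyde unit), C=O
Why: Negishi zirconium-catalysed methylalumination adds methyl and aluminium syn across the terminal alkyne with aluminium at the terminus, so hydroxymethylation of the derived aluminate should give the E-allylic alcohol, the trisubstituted olefins being inert to carboalumination.

Step 4
Reactants: 8 (2E,5E)-3,6,10-trimethylundeca-2,5,9-trien-1-ol
Product: 9 [(2R,3R)-3-[(2E)-3,7-dimethylocta-2,6-dien-1-yl]-3-methyloxiran-2-yl]methanol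
Conditions: Ti(OiPr)4 (10 mol %), D-(−)-diethyl tartrate (12 mol %), t-BuOOH, 4 Å molecular sieves, CH2Cl2, −20 °C
Reagents that add atoms: tert-butyl hydroperoxide, CC(C)(C)OO
Why: Sharpless asymmetric epoxidation is chemoselective for the allylic alcohol olefin and, by analogy with geraniol (which gives the 2S,3S epoxide with L-(+)-tartrate), D-(−)-diethyl tartrate should deliver the 2R,3R epoxide, setting both epoxide centres by reagent control.

Step 5
Reactants: 9 [(2R,3R)-3-[(2E)-3,7-dimethylocta-2,6-dien-1-yl]-3-methyloxiran-2-yl]methanol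
Product: 10 (2S,3R)-3-[(2E)-3,7-dimethylocta-2,6-dien-1-yl]-3-methyloxirane-2-carbaldehyde
Conditions: Dess–Martin periodinane, pyridine, CH2Cl2, 0 °C to rt
Reagents that add atoms: none
Why: Dess–Martin oxidation under pyridine buffering should convert the 2,3-epoxy alcohol to the epoxy aldehyde without opening the epoxide or epimerising C2 (the descriptor changes only through the priority rules).

Step 6
Reactants: 10 (2S,3R)-3-[(2E)-3,7-dimethylocta-2,6-dien-1-yl]-3-methyloxirane-2-carbaldehyde
Product: 11 (1RS)-1-[(2R,3R)-3-[(2E)-3,7-dimethylocta-2,6-dien-1-yl]-3-methyloxiran-2-yl]ethan-1-ol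
Conditions: MeMgBr, THF, −78 °C; then H2O
Reagents that add atoms: methylmagnesium bromide, C[Mg]Br
Why: Grignard 1,2-addition to the aldehyde at −78 °C is much faster than epoxide opening, and the new carbinol centre, formed as a mixture, is erased in the next step.

Step 7
Reactants: 11 (1RS)-1-[(2R,3R)-3-[(2E)-3,7-dimethylocta-2,6-dien-1-yl]-3-methyloxiran-2-yl]ethan-1-ol
Product: 12 1-[(2S,3R)-3-[(2E)-3,7-dimethylocta-2,6-dien-1-yl]-3-methyloxiran-2-yl]ethan-1-one
Conditions: Dess–Martin periodinane, pyridine, CH2Cl2, 0 °C to rt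
Reagents that add atoms: none
Why: Dess–Martin oxidation of the secondary epoxy alcohol should give the α,β-epoxy ketone (acetyl trans to the geranyl group) with both epoxide centres unchanged.

Step 8
Reactants: 12 1-[(2S,3R)-3-[(2E)-3,7-dimethylocta-2,6-dien-1-yl]-3-methyloxiran-2-yl]ethan-1-one
Product: 13 (2S,4E)-2-acetyl-2,5,9-trimethyldeca-4,8-dienal
Conditions: BF3·OEt2 (0.3 equiv), CH2Cl2, −78 to −40 °C; then Et3N, aq. NaHCO3
Reagents that add atoms: none
Why: BF3 coordinates the epoxide oxygen, the bond from oxygen to the tertiary carbon C3 lengthens, and the acetyl group shifts from C2 to C3 on the face anti to the departing oxygen while the C2–O bond becomes the formyl C=O (House–Meinwald 1,2-acyl shift of an α,β-epoxy ketone). The closest known reaction type is the Lewis acid rearrangement of β,β-disubstituted α,β-epoxy ketones to 2,2-disubstituted 1,3-dicarbonyl compounds, which is concerted and proceeds with inversion at the migration terminus. No ring is closed; the one new C–C bond joins the quaternary carbon (later C4 of ring B) to the acetyl carbon (later C5, its methyl later C6), and the formyl carbon becomes C3. The quaternary stereocentre is controlled only by the configuration of the tertiary epoxide carbon set in step 4, so the (2S,3R)-epoxy ketone should give the (S)-keto aldehyde. The step needs acyl migration to outrun the hydride shift from C2 (to a 1,2-diketone), fluoride capture and participation of the homoallylic trisubstituted olefin; the high migratory aptitude of acyl in a concerted anti shift, low temperature and substoichiometric BF3·OEt2 in a non-nucleophilic solvent should secure this.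

Step 9
Reactants: 13 (2S,4E)-2-acetyl-2,5,9-trimethyldeca-4,8-dienal
Product: 14 (2R,4E)-2-acetyl-2,5,9-trimethyldeca-4,8-dienoic acid
Conditions: NaClO2, NaH2PO4, 2-methylbut-2-ene (excess), t-BuOH/H2O, 0 °C; cold extraction, used at once
Reagents that add atoms: sodium chlorite, [Na+].[O-]Cl=O
Why: Pinnick oxidation converts the hindered, non-enolisable aldehyde to the acid while 2-methylbut-2-ene scavenges HOCl and so spares the trisubstituted olefins; the β-keto acid is kept cold and carried on directly to avoid decarboxylation.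

Step 10
Reactants: 14 (2R,4E)-2-acetyl-2,5,9-trimethyldeca-4,8-dienoic acid; 15 methyl acetoacetate
Product: 17 methyl (4R,6E)-2,4-diacetyl-4,7,11-trimethyl-3-oxododeca-6,10-dienoate, via acid chloride 16 (not isolated)
Conditions: 1-chloro-N,N,2-trimethylprop-1-en-1-amine (Ghosez's reagent), CH2Cl2, 0 °C; then 15, MgCl2, pyridine, CH2Cl2, 0 °C to rt
Reagents that add atoms: none
Why: Ghosez's reagent forms the acid chloride under neutral conditions (no HCl to add to the olefins), and MgCl2/pyridine soft enolisation of methyl acetoacetate gives C- rather than O-acylation, a standard route to 2-acylacetoacetates; the quaternary centre cannot enolise and is not touched.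

Step 11
Reactants: 17 methyl (4R,6E)-2,4-diacetyl-4,7,11-trimethyl-3-oxododeca-6,10-dienoate
Product: 18 (4R)-2-acetyl-4-[(2E)-3,7-dimethylocta-2,6-dien-1-yl]-3,5-dihydroxy-4-methylcyclohexa-2,5-dien-1-one
Conditions: LiN(SiMe3)2 (2.5 equiv), THF, −78 to 0 °C; then aq. HCl
Reagents that add atoms: none
Why: Dieckmann (intramolecular Claisen) condensation: once the tricarbonyl methine is deprotonated, the kinetic enolate of the only enolisable methyl ketone attacks the ester in a 6-exo-trig closure, and irreversible loss of methoxide to the strongly stabilised trione anion should pull any reversible aldol addition to the enolate-masked acetyl group back; the quaternary centre is not involved.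

Step 12
Reactants: 19 1-(2,4,6-trihydroxyphenyl)butan-1-one; 20 3-chloro-3-methylbut-1-yne
Product: 21 1-{2,6-dihydroxy-4-[(2-methylbut-3-yn-2-yl)oxy]phenyl}butan-1-one
Conditions: CuCl2·2H2O (1 mol %), DBU (1.05 equiv), MeCN, 0 °C
Reagents that add atoms: none
Why: Copper-catalysed propargylic etherification of phenols with tertiary propargylic chlorides is well established, and with one equivalent of base the most acidic, non-chelated para hydroxyl of the acylphloroglucinol should be alkylated selectively.

Step 13
Reactants: 21 1-{2,6-dihydroxy-4-[(2-methylbut-3-yn-2-yl)oxy]phenyl}butan-1-one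
Product: 22 1-(5,7-dihydroxy-2,2-dimethyl-2H-chromen-6-yl)butan-1-one
Conditions: Ph3PAuNTf2 (2 mol %), CH2Cl2, rt
Reagents that add atoms: none
Why: Gold-catalysed 6-endo-dig intramolecular hydroarylation of aryl 1,1-dimethylpropargyl ethers gives 2,2-dimethyl-2H-chromenes with the aryl C–O bond retained, so the pyran oxygen stays para to the butanoyl group and the two equivalent ortho positions lead to one product.

Step 14
Reactants: 22 1-(5,7-dihydroxy-2,2-dimethyl-2H-chromen-6-yl)butan-1-one
Product: 23 1-{8-[(dimethylamino)methyl]-5,7-dihydroxy-2,2-dimethyl-2H-chromen-6-yl}butan-1-one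
Conditions: [CH2=NMe2]I (Eschenmoser's salt), Et3N, CH2Cl2, 0 °C to rt
Reagents that add atoms: N,N-dimethylmethyleneiminium iodide (Eschenmoser's salt), C=[N+](C)C.[I-]
Why: Mannich aminomethylation with a preformed iminium salt should occur at C8, the single free and highly activated aromatic position.

Step 15
Reactants: 18 (4R)-2-acetyl-4-[(2E)-3,7-dimethylocta-2,6-dien-1-yl]-3,5-dihydroxy-4-methylcyclohexa-2,5-dien-1-one; 23 1-{8-[(dimethylamino)methyl]-5,7-dihydroxy-2,2-dimethyl-2H-chromen-6-yl}butan-1-one
Product: 25 CNP0203748.1 [(4R)-2-acetyl-6-[(6-butanoyl-5,7-dihydroxy-2,2-dimethyl-2H-chromen-8-yl)methyl]-4-[(2E)-3,7-dimethylocta-2,6-dien-1-yl]-3,5-dihydroxy-4-methylcyclohexa-2,5-dien-1-one], via ortho-quinone methide 24 (not isolated)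
Conditions: 1,4-dioxane, 90 °C, N2 sweep
Reagents that add atoms: none
Why: Thermal loss of dimethylamine from the ortho-hydroxybenzylamine gives an ortho-quinone methide that is trapped at carbon by the enol of the β-triketone (Michael-type addition), the established way to unsymmetrical methylene-bridged acylphloroglucinols; only C6 of ring B is free, and the quaternary centre is untouched.

**Compound list**

1 | geranyl bromide, (2E)-1-bromo-3,7-dimethylocta-2,6-diene | CC(C)=CCC/C(C)=C/CBr | starting material
2 | ethynyltrimethylsilane | C#C[Si](C)(C)C | starting material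
3 | [(trimethylsilyl)ethynyl]magnesium bromide | C[Si](C)(C)C#C[Mg]Br | intermediate (not isolated)
4 | trimethyl[(4E)-5,9-dimethyldeca-4,8-dien-1-yn-1-yl]silane | C[Si](C)(C)C#CC/C=C(\C)CCC=C(C)C | intermediate
5 | (4E)-5,9-dimethyldeca-4,8-dien-1-yne | C#CC/C=C(\C)CCC=C(C)C | intermediate
6 | dimethyl[(1E,4E)-2,5,9-trimethyldeca-1,4,8-trien-1-yl]alumane | C[Al](C)/C=C(\C)C/C=C(\C)CCC=C(C)C | intermediate (not isolated)
7 | lithium butyl(dimethyl)[(1E,4E)-2,5,9-trimethyldeca-1,4,8-trien-1-yl]aluminate | [Li+].CCCC[Al-](C)(C)/C=C(\C)C/C=C(\C)CCC=C(C)C | intermediate (not isolated)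
8 | (2E,5E)-3,6,10-trimethylundeca-2,5,9-trien-1-ol | OC/C=C(\C)C/C=C(\C)CCC=C(C)C | intermediate
9 | [(2R,3R)-3-[(2E)-3,7-dimethylocta-2,6-dien-1-yl]-3-methyloxiran-2-yl]methanol | OC[C@H]1O[C@]1(C)C/C=C(\C)CCC=C(C)C | intermediate
10 | (2S,3R)-3-[(2E)-3,7-dimethylocta-2,6-dien-1-yl]-3-methyloxirane-2-carbaldehyde | O=C[C@H]1O[C@]1(C)C/C=C(\C)CCC=C(C)C | intermediate
11 | (1RS)-1-[(2R,3R)-3-[(2E)-3,7-dimethylocta-2,6-dien-1-yl]-3-methyloxiran-2-yl]ethan-1-ol (carbinol centre not defined) | CC(O)[C@H]1O[C@]1(C)C/C=C(\C)CCC=C(C)C | intermediate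
12 | 1-[(2S,3R)-3-[(2E)-3,7-dimethylocta-2,6-dien-1-yl]-3-methyloxiran-2-yl]ethan-1-one | CC(=O)[C@H]1O[C@]1(C)C/C=C(\C)CCC=C(C)C | intermediate
13 | (2S,4E)-2-acetyl-2,5,9-trimethyldeca-4,8-dienal | CC(=O)[C@@](C)(C/C=C(\C)CCC=C(C)C)C=O | intermediate
14 | (2R,4E)-2-acetyl-2,5,9-trimethyldeca-4,8-dienoic acid | CC(=O)[C@@](C)(C/C=C(\C)CCC=C(C)C)C(=O)O | intermediate
15 | methyl acetoacetate | COC(=O)CC(C)=O | starting material
16 | (2R,4E)-2-acetyl-2,5,9-trimethyldeca-4,8-dienoyl chloride | CC(=O)[C@@](C)(C/C=C(\C)CCC=C(C)C)C(Cl)=O | intermediate (not isolated)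
17 | methyl (4R,6E)-2,4-diacetyl-4,7,11-trimethyl-3-oxododeca-6,10-dienoate (C2 not defined, largely enolised) | CC(=O)[C@@](C)(C/C=C(\C)CCC=C(C)C)C(=O)C(C(C)=O)C(=O)OC | intermediate
18 | (4R)-2-acetyl-4-[(2E)-3,7-dimethylocta-2,6-dien-1-yl]-3,5-dihydroxy-4-methylcyclohexa-2,5-dien-1-one | O=C1C=C(O)[C@@](C)(C/C=C(\C)CCC=C(C)C)C(O)=C1C(C)=O | intermediate
19 | 1-(2,4,6-trihydroxyphenyl)butan-1-one | CCCC(=O)c1c(O)cc(O)cc1O | starting material
20 | 3-chloro-3-methylbut-1-yne | CC(C)(Cl)C#C | starting material
21 | 1-{2,6-dihydroxy-4-[(2-methylbut-3-yn-2-yl)oxy]phenyl}butan-1-one | CCCC(=O)c1c(O)cc(OC(C)(C)C#C)cc1O | intermediate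
22 | 1-(5,7-dihydroxy-2,2-dimethyl-2H-chromen-6-yl)butan-1-one | CCCC(=O)c1c(O)c2c(cc1O)OC(C)(C)C=C2 | intermediate
23 | 1-{8-[(dimethylamino)methyl]-5,7-dihydroxy-2,2-dimethyl-2H-chromen-6-yl}butan-1-one | CCCC(=O)c1c(O)c2c(c(CN(C)C)c1O)OC(C)(C)C=C2 | intermediate
24 | 6-butanoyl-5-hydroxy-2,2-dimethyl-8-methylidene-2H-chromen-7(8H)-one | CCCC(=O)C1=C(O)C2=C(OC(C)(C)C=C2)C(=C)C1=O | intermediate (not isolated)
25 | CNP0203748.1, (4R)-2-acetyl-6-[(6-butanoyl-5,7-dihydroxy-2,2-dimethyl-2H-chromen-8-yl)methyl]-4-[(2E)-3,7-dimethylocta-2,6-dien-1-yl]-3,5-dihydroxy-4-methylcyclohexa-2,5-dien-1-one | CCCC(=O)c1c(O)c2c(c(CC3=C(O)[C@@](C)(C/C=C(\C)CCC=C(C)C)C(O)=C(C(C)=O)C3=O)c1O)OC(C)(C)C=C2 | target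

**Step count and risks**

Total step count: 15. Longest linear sequence: 12 steps (steps 1–11 and 15, from geranyl bromide); the ring A branch is 3 steps (12–14) before the union.

Steps most likely to fail:

1. Step 8. The opening tertiary epoxide carbon may be intercepted before the acetyl group arrives, by participation of the homoallylic olefin, by a hydride shift from C2 or by fluoride delivery; any of these would lose the chirality transfer. Fallback: setting out from geranyl bromide 1, enantioselective phase-transfer alkylation of tert-butyl 2-methyl-3-oxobutanoate (chiral C2-symmetric N-spiro bis(binaphthyl)ammonium bromide, CsOH·H2O, toluene, −40 °C; catalyst enantiomer chosen for the R ester) would give tert-butyl (2R,4E)-2-acetyl-2,5,9-trimethyldeca-4,8-dienoate F1. Its tert-butyl group is removed with TMSOTf/2,6-lutidine followed by aqueous work-up, and the route is rejoined at keto acid 14.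

2. Step 11. The methyl ketone enolate may add to the acetyl carbonyl and dehydrate (aldol mode) instead of displacing methoxide, or liberated methoxide may cleave the tricarbonyl unit by retro-Claisen reaction. Fallback: setting out from keto acid 14, the ring bonds are made in the opposite order. TMSCHN2 in MeOH/toluene gives methyl (2R,4E)-2-acetyl-2,5,9-trimethyldeca-4,8-dienoate F2. Its kinetic lithium enolate (LiN(SiMe3)2, THF, −78 °C) is acylated with N-methoxy-N-methyl-2-(2-methyl-1,3-dioxolan-2-yl)acetamide to give methyl (2R,4E)-2,5,9-trimethyl-2-[4-(2-methyl-1,3-dioxolan-2-yl)-3-oxobutanoyl]deca-4,8-dienoate F3. Mild deketalisation (PPTS, aqueous acetone) gives methyl (2R,4E)-2-(3,5-dioxohexanoyl)-2,5,9-trimethyldeca-4,8-dienoate F4. NaOMe in MeOH then closes the ring by Claisen attack of the doubly activated diketone carbon on the non-enolisable ester, the mode known for 3,5,7-triketo esters, and the route is rejoined at trione 18.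

3. Step 15. The quinone methide may be consumed by oligomerisation, by O-alkylation or by aminomethyl exchange leading to symmetrical methylene-bridged dimers before the trione captures it. Fallback: setting out from chromene 22, Vilsmeier–Haack formylation (POCl3, DMF, 0 °C to rt) at C8 would give 6-butanoyl-5,7-dihydroxy-2,2-dimethyl-2H-chromene-8-carbaldehyde F5. Organocatalytic reductive Knoevenagel alkylation of trione 18 with this aldehyde (L-proline cat., Hantzsch ester, CH2Cl2, rt) reduces the Knoevenagel adduct in situ by hydride transfer, and the route is rejoined at target 25.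

Further compounds
F1 | step 8 | tert-butyl (2R,4E)-2-acetyl-2,5,9-trimethyldeca-4,8-dienoate | CC(=O)[C@@](C)(C/C=C(\C)CCC=C(C)C)C(=O)OC(C)(C)C
F2 | step 11 | methyl (2R,4E)-2-acetyl-2,5,9-trimethyldeca-4,8-dienoate | CC(=O)[C@@](C)(C/C=C(\C)CCC=C(C)C)C(=O)OC
F3 | step 11 | methyl (2R,4E)-2,5,9-trimethyl-2-[4-(2-methyl-1,3-dioxolan-2-yl)-3-oxobutanoyl]deca-4,8-dienoate | CC1(CC(=O)CC(=O)[C@@](C)(C/C=C(\C)CCC=C(C)C)C(=O)OC)OCCO1
F4 | step 11 | methyl (2R,4E)-2-(3,5-dioxohexanoyl)-2,5,9-trimethyldeca-4,8-dienoate | CC(=O)CC(=O)CC(=O)[C@@](C)(C/C=C(\C)CCC=C(C)C)C(=O)OC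
F5 | step 15 | 6-butanoyl-5,7-dihydroxy-2,2-dimethyl-2H-chromene-8-carbaldehyde | CCCC(=O)c1c(O)c2c(c(C=O)c1O)OC(C)(C)C=C2
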